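**Retrosynthetic overview**
1. Side chain last: the C12–C13 bond comes from alkylating an α-(phenylthio)butyrolactone enolate with a C12 iodide, then sulfoxide elimination to the butenolide; the C17 aldehyde and the C18/C19 diol are unmasked in the final step.
2. Ring A is formed second, by the C1–C10 bond: a 6-endo vinyl-radical cyclization onto the C5=C10 alkene of a cyclohexene, with C5–H delivered by hydrogen-atom transfer to give the trans-decalin.
3. Ring B is formed first: an asymmetric Diels–Alder reaction of acrolein (C7, C8, C17) with a 2-malonyl-1,3-diene (C6, C5, C10, C9) sets C9; C8 is corrected later by epimerization.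
4. The diene comes from Pd-catalysed SN2′ coupling of dimethyl malonate with an α-allenic carbonate (indium Barbier reaction of 3-(benzyloxy)propanal), then C-allylation with 1,3-dibromopropene.
5. Enabling feature: C4, the carbon carrying both CH2OH groups, is a malonate carbon. As a quaternary gem-diester it ties the C1–C3 arm to C5 of ring B, so that C10 (the methyl-bearing quaternary carbon between C5 and C9) is the only accessible terminus of the tetrasubstituted C5=C10 alkene, and C9 next to it steers the face of attack.

Key step: step 7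

Assumption: labdane numbering is used throughout (decalin C1–C10, side chain C11–C16, formyl C17 on C8, hydroxymethyls C18/C19 on C4, methyl C20), the target being (5S,8S,9R,10S); the imidazolidinone Diels–Alder catalyst is taken to follow its usual facial model, and its enantiomer is used if the sense proves opposite.

**Route**

Step 1
Reactants: 1 3-(benzyloxy)propanal; 2 1-bromobut-2-yne
Product: 4 allenyl carbinol (racemic), via organoindium bromide 3 (not isolated)
Conditions: In powder, THF/H2O 1:1, rt
Reagents that add atoms: none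
Why: Indium-mediated Barbier reaction in which the γ-methyl propargylindium reacts in the SE2′ sense to give the α-allenic alcohol; the carbinol centre is racemic and is destroyed in step 3.

Step 2
Reactants: 4 allenyl carbinol
Product: 5 allenyl methyl carbonate
Conditions: ClCO2Me, pyridine, DMAP (cat.), CH2Cl2, 0 °C
Reagents that add atoms: methyl chloroformate COC(=O)Cl
Why: O-acylation of the secondary alcohol installs the carbonate leaving group needed for palladium ionization; no stereocentre of the target is involved.

Step 3
Reactants: 5 allenyl methyl carbonate; 6 dimethyl malonate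
Product: 7 dienyl malonate
Conditions: Pd2(dba)3 (2.5 mol%), dppe (6 mol%), THF, 50 °C
Reagents that add atoms: none
Why: Tsuji–Trost-type SN2′ substitution of an α-allenic carbonate, in which zerovalent palladium gives a 1,3-dien-2-yl palladium species that couples with the malonate at the central carbon, forming the C4–C5 bond and the (E)-C9=C10 alkene with the larger groups anti.

Step 4
Reactants: 7 dienyl malonate; 8 1,3-dibromopropene (E/Z mixture)
Product: 10 bromoallyl dienyl malonate, via sodium enolate 9 (not isolated)
Conditions: NaH, THF/DMF, 0 °C → rt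
Reagents that add atoms: none
Why: Malonate C-alkylation (SN2 at the allylic bromide) makes C4 quaternary and attaches C1–C3 with the vinyl bromide that later serves as radical precursor; the alkene geometry of the bromide is irrelevant because the vinyl radical inverts.

Step 5
Reactants: 10 bromoallyl dienyl malonate; 11 acrolein
Product: 12 (8R,9R)-cyclohexene aldehyde
Conditions: acrolein (3 equiv), (5S)-5-benzyl-2,2,3-trimethylimidazolidin-4-one·HCl (20 mol%), MeCN/H2O 95:5, −10 °C → rt
Reagents that add atoms: none
Why: Iminium-catalysed asymmetric Diels–Alder reaction that builds ring B; the diene adds to the iminium face remote from the catalyst benzyl group with "ortho" regiochemistry (C9 to the α-carbon) and endo topology, which sets C9 (R) and C8 (R, formyl cis to the side chain).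

Step 6
Reactants: 12 (8R,9R)-cyclohexene aldehyde
Product: 15 (8R,9R)-cyclohexene nitrile, via oxime 13 (not isolated), via O-acetyl oxime 14 (not isolated)
Conditions: NH2OH·HCl, pyridine, EtOH, rt; then Ac2O, pyridine, 80 °C
Reagents that add atoms: hydroxylamine hydrochloride NO.Cl
Why: Oxime formation and dehydration convert C17 into a small, radical-inert nitrile that stays equatorial in the reacting cyclohexene; C8 and C9 are untouched.

Step 7
Reactants: 15 (8R,9R)-cyclohexene nitrile
Product: 18 (5S,8R,9R,10S)-octalin nitrile diester, via vinyl radical 16 (not isolated), via tertiary C5 radical 17 (not isolated)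
Conditions: Bu3SnH (1.3 equiv, syringe pump), AIBN (0.2 equiv), PhH (0.005 M), 80 °C
Reagents that add atoms: none
Why: Tin-hydride vinyl-radical cyclization: Bu3Sn• abstracts bromine, the C1 σ-radical (E and Z converge by inversion) adds to C10 of the tetrasubstituted C5=C10 alkene, and the tertiary C5 radical is reduced by Bu3SnH; the closest known reaction type is the stannane-mediated cyclization of vinyl bromides onto cyclohexenes that builds quaternary ring-fusion carbons. Ring A closes in the 6-endo-trig mode, either directly or by 5-exo closure followed by 3-exo/ring-opening rearrangement at low stannane concentration. C10 is controlled by C9: A(1,2) strain with the C10 methyl places the C9 side chain pseudoaxial on the α face (the nitrile stays equatorial), so C1 bonds to the β face. C5 is set by hydrogen-atom transfer to the face opposite the C10 methyl and the axial C4 ester, which should give the trans ring fusion. The step needs 6-endo over 5-exo attack and cyclization before reduction; the quaternary C4 next to C5 (5-exo would create two adjacent quaternary carbons), the gem-diester effect and slow stannane addition are what secure this.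

Step 8
Reactants: 18 (5S,8R,9R,10S)-octalin nitrile diester
Product: 20 (8R)-diol aldehyde, via aldimine 19 (not isolated)
Conditions: i-Bu2AlH (DIBAL-H, 7 equiv), CH2Cl2, −78 → 0 °C; then 1 M HCl, 0 °C
Reagents that add atoms: water O
Why: Hydride reduction of both methyl esters to the C18/C19 alcohols and of the nitrile to the N-aluminio aldimine, which is hydrolysed on work-up to the C17 aldehyde; no stereocentre changes.

Step 9
Reactants: 20 (8R)-diol aldehyde
Product: 22 acetonide dimethyl acetal, via equatorial aldehyde 21 (not isolated)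
Conditions: K2CO3, MeOH, rt; then CSA, Me2C(OMe)2, HC(OMe)3, rt
Reagents that add atoms: 2,2-dimethoxypropane COC(C)(C)OC; trimethyl orthoformate COC(OC)OC
Why: Base-mediated enolate epimerization moves the axial formyl group (1,3-diaxial to the C10 methyl) to the equatorial (8S) position under thermodynamic control, and acid-catalysed acetalization then protects the 1,3-diol as the acetonide and the aldehyde as its dimethyl acetal.

Step 10
Reactants: 22 acetonide dimethyl acetal
Product: 23 C12 alcohol
Conditions: H2 (1 atm), 10% Pd/C, EtOAc/EtOH, rt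
Reagents that add atoms: none
Why: Heterogeneous hydrogenation saturates the C1=C2 alkene and hydrogenolyses the benzyl ether in one operation; no new stereocentre is formed.

Step 11
Reactants: 23 C12 alcohol
Product: 24 C12 iodide
Conditions: I2, PPh3, imidazole, CH2Cl2, 0 °C → rt
Reagents that add atoms: iodine II
Why: Appel-type iodination of the unhindered primary alcohol under imidazole buffering, which both acetals tolerate.

Step 12
Reactants: 25 α-bromo-γ-butyrolactone; 26 thiophenol
Product: 27 α-(phenylthio)-γ-butyrolactone (racemic)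
Conditions: Et3N, CH2Cl2, 0 °C → rt
Reagents that add atoms: none
Why: SN2 displacement of the α-bromide by thiolate gives the lactone whose sulfur later delivers the ring double bond; its stereocentre is lost in step 15.

Step 13
Reactants: 27 α-(phenylthio)-γ-butyrolactone; 24 C12 iodide
Product: 29 sulfide lactone, via lithium enolate 28 (not isolated)
Conditions: LDA, THF, −78 °C; then 24, HMPA, −78 °C → rt
Reagents that add atoms: none
Why: Enolate alkylation (SN2 at the primary iodide) forms the C12–C13 bond; the new sulfur-bearing quaternary centre forms as a mixture and is removed in step 15.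

Step 14
Reactants: 29 sulfide lactone
Product: 30 sulfoxide lactone
Conditions: mCPBA (1.0 equiv), NaHCO3, CH2Cl2, −78 → 0 °C
Reagents that add atoms: 3-chloroperoxybenzoic acid O=C(OO)c1cccc(Cl)c1
Why: Chemoselective sulfide-to-sulfoxide oxidation with one equivalent of peracid; no alkene is present and the acetals are inert.

Step 15
Reactants: 30 sulfoxide lactone
Product: 31 butenolide acetal
Conditions: PhMe, CaCO3, 110 °C
Reagents that add atoms: none
Why: Thermal syn-elimination of the sulfoxide toward the ring methylene (C14) gives the conjugated endocyclic C13=C14 butenolide.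

Step 16
Reactants: 31 butenolide acetal
Product: 32 target (5S,8S,9R,10S)
Conditions: 2 M HCl/THF 1:3, rt
Reagents that add atoms: water O
Why: Acid-catalysed hydrolysis of the acetonide and the dimethyl acetal releases the diol and the equatorial aldehyde without touching the butenolide; all four stereocentres are already in place.

**Compound list**
1 | 3-(benzyloxy)propanal | O=CCCOCc1ccccc1 | starting material
2 | 1-bromobut-2-yne | CC#CCBr | starting material
3 | but-2-yn-1-ylindium dibromide (simplest formulation of the organoindium species, not isolated) | CC#CC[In](Br)Br | intermediate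
4 | rac-6-(benzyloxy)-3-methylhexa-1,2-dien-4-ol | C=C=C(C)C(O)CCOCc1ccccc1 | intermediate
5 | rac-6-(benzyloxy)-3-methylhexa-1,2-dien-4-yl methyl carbonate | C=C=C(C)C(OC(=O)OC)CCOCc1ccccc1 | intermediate
6 | dimethyl malonate | COC(=O)CC(=O)OC | starting material
7 | dimethyl 2-[(3E)-6-(benzyloxy)-3-methylhexa-1,3-dien-2-yl]malonate | C=C(C(C(=O)OC)C(=O)OC)/C(C)=C/CCOCc1ccccc1 | intermediate
8 | 1,3-dibromoprop-1-ene (E/Z mixture) | BrCC=CBr | starting material
9 | sodium enolate of 7 (not isolated) | COC(=O)C(C(=C)/C(C)=C/CCOCc1ccccc1)=C([O-])OC.[Na+] | intermediate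
10 | dimethyl 2-[(3E)-6-(benzyloxy)-3-methylhexa-1,3-dien-2-yl]-2-(3-bromoprop-2-en-1-yl)malonate (bromoalkene E/Z) | C=C(C(CC=CBr)(C(=O)OC)C(=O)OC)/C(C)=C/CCOCc1ccccc1 | intermediate
11 | acrolein | C=CC=O | starting material
12 | dimethyl 2-[(3R,4R)-3-[2-(benzyloxy)ethyl]-4-formyl-2-methylcyclohex-1-en-1-yl]-2-(3-bromoprop-2-en-1-yl)malonate (labdane 8R,9R; formyl cis to side chain) | CC1=C(C(CC=CBr)(C(=O)OC)C(=O)OC)CC[C@@H](C=O)[C@H]1CCOCc1ccccc1 | intermediate
13 | oxime of 12 (not isolated) | CC1=C(C(CC=CBr)(C(=O)OC)C(=O)OC)CC[C@@H](C=NO)[C@H]1CCOCc1ccccc1 | intermediate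
14 | O-acetyl oxime of 12 (not isolated) | CC1=C(C(CC=CBr)(C(=O)OC)C(=O)OC)CC[C@@H](C=NOC(C)=O)[C@H]1CCOCc1ccccc1 | intermediate
15 | dimethyl 2-[(3R,4R)-3-[2-(benzyloxy)ethyl]-4-cyano-2-methylcyclohex-1-en-1-yl]-2-(3-bromoprop-2-en-1-yl)malonate (labdane 8R,9R) | CC1=C(C(CC=CBr)(C(=O)OC)C(=O)OC)CC[C@@H](C#N)[C@H]1CCOCc1ccccc1 | intermediate
16 | C1 vinyl radical from 15 (not isolated) | CC1=C(C(CC=[CH])(C(=O)OC)C(=O)OC)CC[C@@H](C#N)[C@H]1CCOCc1ccccc1 | intermediate
17 | (8R,9R,10S) bicyclic tertiary C5 radical (not isolated) | C[C@@]12C=CCC(C(=O)OC)(C(=O)OC)[C]1CC[C@@H](C#N)[C@H]2CCOCc1ccccc1 | intermediate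
18 | dimethyl (4aS,5R,6R,8aS)-5-[2-(benzyloxy)ethyl]-6-cyano-4a-methyl-4a,5,6,7,8,8a-hexahydronaphthalene-1,1(2H)-dicarboxylate (labdane 5S,8R,9R,10S; trans-fused, nitrile axial) | C[C@@]12C=CCC(C(=O)OC)(C(=O)OC)[C@H]1CC[C@@H](C#N)[C@H]2CCOCc1ccccc1 | intermediate
19 | (5S,8R,9R,10S) C17 aldimine diol (not isolated) | C[C@@]12C=CCC(CO)(CO)[C@H]1CC[C@@H](C=N)[C@H]2CCOCc1ccccc1 | intermediate
20 | (1R,2R,4aS,8aS)-1-[2-(benzyloxy)ethyl]-5,5-bis(hydroxymethyl)-8a-methyl-1,2,3,4,4a,5,6,8a-octahydronaphthalene-2-carbaldehyde (labdane 5S,8R,9R,10S; formyl axial) | C[C@@]12C=CCC(CO)(CO)[C@H]1CC[C@@H](C=O)[C@H]2CCOCc1ccccc1 | intermediate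
21 | (1R,2S,4aS,8aS) C8 epimer of 20 (labdane 5S,8S,9R,10S; formyl equatorial; not isolated) | C[C@@]12C=CCC(CO)(CO)[C@H]1CC[C@H](C=O)[C@H]2CCOCc1ccccc1 | intermediate
22 | (5S,8S,9R,10S) C18/C19 acetonide, C17 dimethyl acetal, C12 benzyl ether, C1=C2 alkene | C[C@@]12C=CCC3(COC(C)(C)OC3)[C@H]1CC[C@H](C(OC)OC)[C@H]2CCOCc1ccccc1 | intermediate
23 | (5S,8S,9R,10S) saturated acetonide dimethyl acetal with C12 alcohol | C[C@@]12CCCC3(COC(C)(C)OC3)[C@H]1CC[C@H](C(OC)OC)[C@H]2CCO | intermediate
24 | (5S,8S,9R,10S) C12 iodide | C[C@@]12CCCC3(COC(C)(C)OC3)[C@H]1CC[C@H](C(OC)OC)[C@H]2CCI | intermediate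
25 | 3-bromodihydrofuran-2(3H)-one (α-bromo-γ-butyrolactone, racemic) | O=C1OCCC1Br | starting material
26 | thiophenol | Sc1ccccc1 | starting material
27 | 3-(phenylthio)dihydrofuran-2(3H)-one (racemic) | O=C1OCCC1Sc1ccccc1 | intermediate
28 | lithium enolate of 27 (not isolated) | [Li+].[O-]C1=C(Sc2ccccc2)CCO1 | intermediate
29 | (5S,8S,9R,10S) C13 phenylthio lactone (mixture at C13) | C[C@@]12CCCC3(COC(C)(C)OC3)[C@H]1CC[C@H](C(OC)OC)[C@H]2CCC1(Sc2ccccc2)CCOC1=O | intermediate
30 | (5S,8S,9R,10S) C13 phenylsulfinyl lactone (mixture at C13 and S) | C[C@@]12CCCC3(COC(C)(C)OC3)[C@H]1CC[C@H](C(OC)OC)[C@H]2CCC1(S(=O)c2ccccc2)CCOC1=O | intermediate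
31 | (5S,8S,9R,10S) butenolide with acetonide and dimethyl acetal | C[C@@]12CCCC3(COC(C)(C)OC3)[C@H]1CC[C@H](C(OC)OC)[C@H]2CCC1=CCOC1=O | intermediate
32 | (1R,2S,4aS,8aS)-5,5-bis(hydroxymethyl)-8a-methyl-1-[2-(2-oxo-2,5-dihydrofuran-3-yl)ethyl]decahydronaphthalene-2-carbaldehyde | C[C@@]12CCCC(CO)(CO)[C@H]1CC[C@H](C=O)[C@H]2CCC1=CCOC1=O | target

**Count and risks**
Total step count: 16. Longest linear sequence: 15 (steps 1–11 and 13–16; step 12 prepares the lactone reagent).

Three steps most likely to fail:

1. Step 7. The hydrogen-atom transfer to the C5 radical may show poor facial selectivity: the chair that leads to the trans-decalin forces the C8 nitrile axial, syn to the C10 methyl, so the cis-fused isomer may compete. The vinyl radical may also be reduced or close 5-exo before the 6-endo closure. Fallback: set C8 before ring closure, so that ring B is an all-equatorial chair when hydrogen is delivered. It sets out from nitrile 15, which is equilibrated at C8 with KOt-Bu in t-BuOH; the (8S,9R)-cyclohexene nitrile F1 is separated and 15 recycled. F1 is cyclized with Bu3SnH/AIBN to the C8-equatorial octalin nitrile F2, which DIBAL-H reduction converts directly into aldehyde 21; the acetalization stage of step 9 then returns to the route at 22.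

2. Step 5. The 2,3-disubstituted diene carries a quaternary group at C5 and may react sluggishly with the iminium dienophile, with loss of regio- and enantioselectivity. Fallback: a Lewis-acid Diels–Alder reaction with a covalently bound chiral auxiliary. It sets out from diene 10, which reacts with (S)-3-acryloyl-4-benzyl-1,3-oxazolidin-2-one and Et2AlCl in CH2Cl2 at −78 °C to give the imide cycloadduct F3. LiBH4 cleaves the auxiliary to the primary alcohol F4, and Swern oxidation ((COCl)2, DMSO, Et3N) returns to the route at aldehyde 12.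

3. Step 15. The sulfoxide may eliminate toward the side-chain methylene (C12), giving the exocyclic alkylidene lactone instead of the butenolide. Fallback: attach the ready-made butenolide by cross-coupling. It sets out from iodide 24, which is converted with Zn dust and LiCl in THF into the alkylzinc iodide F5; Negishi coupling with 3-bromofuran-2(5H)-one (Pd(OAc)2, SPhos, THF, rt) returns to the route at butenolide acetal 31, bypassing steps 12–15.

**Further compounds**
F1 | step 7 | dimethyl 2-[(3R,4S)-3-[2-(benzyloxy)ethyl]-4-cyano-2-methylcyclohex-1-en-1-yl]-2-(3-bromoprop-2-en-1-yl)malonate (labdane 8S,9R) | CC1=C(C(CC=CBr)(C(=O)OC)C(=O)OC)CC[C@H](C#N)[C@H]1CCOCc1ccccc1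
F2 | step 7 | dimethyl (4aS,5R,6S,8aS)-5-[2-(benzyloxy)ethyl]-6-cyano-4a-methyl-4a,5,6,7,8,8a-hexahydronaphthalene-1,1(2H)-dicarboxylate (labdane 5S,8S,9R,10S; nitrile equatorial) | C[C@@]12C=CCC(C(=O)OC)(C(=O)OC)[C@H]1CC[C@H](C#N)[C@H]2CCOCc1ccccc1
F3 | step 5 | (8R,9R) N-acyl oxazolidinone Diels–Alder adduct of 10 with (S)-3-acryloyl-4-benzyl-1,3-oxazolidin-2-one | CC1=C(C(CC=CBr)(C(=O)OC)C(=O)OC)CC[C@@H](C(=O)N2[C@@H](Cc3ccccc3)COC2=O)[C@H]1CCOCc1ccccc1
F4 | step 5 | (8R,9R) primary alcohol corresponding to aldehyde 12 | CC1=C(C(CC=CBr)(C(=O)OC)C(=O)OC)CC[C@@H](CO)[C@H]1CCOCc1ccccc1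
F5 | step 15 | (5S,8S,9R,10S) C12 alkylzinc iodide from 24 | C[C@@]12CCCC3(COC(C)(C)OC3)[C@H]1CC[C@H](C(OC)OC)[C@H]2CC[Zn]I
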